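**Retrosynthetic overview**
1. The C7 acetate and the C10 chlorine are put on last: acetylation of a C7 alcohol freed from its silyl ether, and epoxidation of the parent enone followed by HCl opening.
2. The only ring is unfolded from a furan: a 5-octenyl-2-furylcarbinol rearranges (Piancatelli) with formation of the C8–C12 bond, the furan oxygen becoming the C9 ketone and water supplying the C12 hydroxyl.
3. The feature used is the ring C8–C9–C10–C11–C12 with C9=O, C10=C11, the tertiary carbinol C12 (OH, octenyl) and the methine C8 (C1–C7 chain): a 4-hydroxy-4-alkyl-5-substituted cyclopent-2-enone, which is what a 2,5-disubstituted furan with a carbinol on one α-substituent rearranges to.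
4. The furylcarbinol comes from 2-bromo-5-[(Z)-oct-2-enyl]furan (furan plus (Z)-1-bromooct-2-ene) and a C1–C8 aldehyde (Z-selective Wittig on (R)-glyceraldehyde acetonide, which supplies C7).
5. Ring order: furan bought, alkylated, joined to C1–C8, then converted into the cyclopentenone (the single ring-forming event); C8 is equilibrated afterwards and no C–C bond is made after the rearrangement.

Key step: step 11

Remark: positions are given in prostaglandin numbering (C1 = ester carbon, ring = C8–C12); (R)-2,3-O-isopropylideneglyceraldehyde is taken as bought and distilled just before use.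

**Route**

Step 1
Reactants: 1 (Z)-oct-2-en-1-ol
Product: 2 (Z)-1-bromooct-2-ene
Conditions: CBr4, PPh3, CH2Cl2, 0 °C
Reagents that add atoms: carbon tetrabromide, BrC(Br)(Br)Br
Why: Appel bromination, in which bromide displaces the alkoxyphosphonium group by SN2 at the primary carbon under neutral cold conditions, so neither allylic transposition nor Z to E isomerisation is expected.

Step 2
Reactants: 3 furan; 2 (Z)-1-bromooct-2-ene
Product: 5 2-[(Z)-oct-2-enyl]furan, via 2-furyllithium 4 (not isolated)
Conditions: n-BuLi, THF, −78 to 0 °C; then 2, −78 °C to rt (furan in excess)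
Reagents that add atoms: none
Why: α-lithiation of furan followed by SN2 alkylation of the organolithium at the primary allylic carbon, a known way to 2-allylfurans that leaves the Z alkene untouched.

Step 3
Reactants: 5 2-[(Z)-oct-2-enyl]furan
Product: 6 2-bromo-5-[(Z)-oct-2-enyl]furan
Conditions: NBS, DMF, −20 to 0 °C, dark; filtered through basic alumina and used at once
Reagents that add atoms: N-bromosuccinimide, O=C1CCC(=O)N1Br
Why: electrophilic aromatic bromination at the free α position of the electron-rich 2-alkylfuran, much faster than attack on the isolated alkene, installed so that the later metalation runs by bromine–lithium exchange and not by deprotonation of the furfurylic-allylic CH2.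

Step 4
Reactants: 7 (R)-2,3-O-isopropylideneglyceraldehyde; 8 (4-carboxybutyl)triphenylphosphonium bromide
Product: 10 (5Z,7S)-7,8-(isopropylidenedioxy)oct-5-enoic acid, via phosphorus ylide 9 (not isolated)
Conditions: NaN(SiMe3)2 (2 equiv), THF, 0 °C; then 7, −78 °C to rt; aq. HCl to pH 4
Reagents that add atoms: none
Why: Wittig olefination with a non-stabilised ylide under lithium-free conditions gives the Z alkene under kinetic control, and the C7 stereocentre is carried over from the aldehyde without enolisation at −78 °C (its descriptor becomes S only through the priority rules).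

Step 5
Reactants: 10 (5Z,7S)-7,8-(isopropylidenedioxy)oct-5-enoic acid
Product: 11 methyl (5Z,7S)-7,8-(isopropylidenedioxy)oct-5-enoate
Conditions: MeI, K2CO3, DMF, rt
Reagents that add atoms: iodomethane, CI
Why: SN2 O-alkylation of the potassium carboxylate, which avoids the acid that would open the acetonide.

Step 6
Reactants: 11 methyl (5Z,7S)-7,8-(isopropylidenedioxy)oct-5-enoate
Product: 12 methyl (5Z,7S)-7,8-dihydroxyoct-5-enoate
Conditions: p-TsOH·H2O (cat.), MeOH/H2O 9:1, rt
Reagents that add atoms: none
Why: acid-catalysed hydrolysis of the isopropylidene acetal, to which the methyl ester in aqueous methanol and the stereocentre are indifferent.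

Step 7
Reactants: 12 methyl (5Z,7S)-7,8-dihydroxyoct-5-enoate
Product: 13 methyl (5Z,7S)-7,8-bis(tert-butyldimethylsilyloxy)oct-5-enoate
Conditions: TBSCl (2.5 equiv), imidazole, DMF, rt
Reagents that add atoms: tert-butyldimethylsilyl chloride, CC(C)(C)[Si](C)(C)Cl
Why: standard silylation of both hydroxyls through the N-silylimidazolium species.

Step 8
Reactants: 13 methyl (5Z,7S)-7,8-bis(tert-butyldimethylsilyloxy)oct-5-enoate
Product: 14 methyl (5Z,7S)-7-(tert-butyldimethylsilyloxy)-8-hydroxyoct-5-enoate
Conditions: HF·pyridine, pyridine/THF, 0 °C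
Reagents that add atoms: none
Why: selective protodesilylation, the less hindered primary silyl ether being cleaved by buffered HF·pyridine well before the secondary allylic one, a known differentiation of bis-silyl ethers of 1,2-diols.

Step 9
Reactants: 14 methyl (5Z,7S)-7-(tert-butyldimethylsilyloxy)-8-hydroxyoct-5-enoate
Product: 15 methyl (5Z,7S)-7-(tert-butyldimethylsilyloxy)-8-oxooct-5-enoate
Conditions: Dess–Martin periodinane, NaHCO3, CH2Cl2, 0 °C to rt; used crude at once
Reagents that add atoms: none
Why: Dess–Martin oxidation of the primary alcohol under buffered non-basic conditions, chosen because this α-silyloxy β,γ-unsaturated aldehyde epimerises and conjugates easily.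

Step 10
Reactants: 6 2-bromo-5-[(Z)-oct-2-enyl]furan; 15 methyl (5Z,7S)-7-(tert-butyldimethylsilyloxy)-8-oxooct-5-enoate
Product: 17 methyl (5Z,7S,8RS)-7-(tert-butyldimethylsilyloxy)-8-hydroxy-8-{5-[(Z)-oct-2-enyl]furan-2-yl}oct-5-enoate, via 5-octenyl-2-furyllithium 16 (not isolated)
Conditions: n-BuLi (slightly less than 6), THF, −78 °C; then 15, −78 °C; AcOH quench at −78 °C; chromatography on Et3N-deactivated silica
Reagents that add atoms: none
Why: bromine–lithium exchange at −78 °C outruns deprotonation of the doubly activated CH2, and the furyllithium adds to the aldehyde far faster than to the methyl ester (1,2-carbonyl addition); the carbinol centre is formed as both epimers on purpose because the next step erases it, and the cold acid quench guards C7 against base.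

Step 11
Reactants: 17 methyl (5Z,7S,8RS)-7-(tert-butyldimethylsilyloxy)-8-hydroxy-8-{5-[(Z)-oct-2-enyl]furan-2-yl}oct-5-enoate
Product: 20 methyl (5Z,7S,8S,12R,14Z)-7-(tert-butyldimethylsilyloxy)-12-hydroxy-9-oxoprosta-5,10,14-trienoate, via furfuryl cation 18 (not isolated), via pentadienyl cation 19 (not isolated)
Conditions: ZnCl2, 1,4-dioxane/H2O 3:1, pH 5–6, 65 °C
Reagents that add atoms: water, O
Why: ZnCl2-assisted loss of the carbinol hydroxyl from either C8 epimer of 17 gives the single furfuryl cation 18; water adds at the octenyl-bearing furan carbon (C12), the ring C–O bond opens to the 1,4-dihydroxypentadienyl cation 19, and a thermal conrotatory 4π electrocyclisation forms the C8–C12 bond and with it the only carbocycle, the hydroxyallyl cation then losing a proton so that the former furan oxygen becomes the C9 ketone. This is the Piancatelli rearrangement, known for 5-alkyl-2-furylcarbinols with ZnCl2 in warm aqueous organic solvent, a near-neutral medium that should leave the ester, the silyl ether and the two Z alkenes alone. On the C8 terminus the side chain lies outside, and on C12 the hydroxyl is expected outside with the octenyl CH2 inside, as the heteroatom is placed in the known closures of 5-substituted furylcarbinols, so conrotation should first give 20 with the C8 arm trans to the C12 hydroxyl; C8 is epimerisable and is corrected in step 12. C12 cannot be corrected later, so the selectivity the step needs is torquoselectivity, the sense of conrotation relative to C7: with the C7 hydrogen eclipsing the C9–OH bond (1,3-allylic strain), the alkenyl chain anti to the forming bond where it stays clear of the inward octenyl CH2, and the silyloxy oxygen on the bonding face, the (7S) centre from D-glyceraldehyde should deliver the C12 configuration of the target. Water attack at C12 and bond formation from C8 are fixed by the structure of the furfuryl cation, so no regiochemical choice arises. The relay from C7 has no direct precedent in this rearrangement, so the configuration of 20 would have to be secured (nOe contacts, chemical correlation) before the route goes on; slow closure of the 5-alkylfuran and loss of the C7 silyloxy group once the ketone exists are the other hazards.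

Step 12
Reactants: 20 methyl (5Z,7S,8S,12R,14Z)-7-(tert-butyldimethylsilyloxy)-12-hydroxy-9-oxoprosta-5,10,14-trienoate
Product: 21 methyl (5Z,7S,8R,12R,14Z)-7-(tert-butyldimethylsilyloxy)-12-hydroxy-9-oxoprosta-5,10,14-trienoate
Conditions: 10-camphorsulfonic acid (cat.), CH2Cl2, rt, to constant isomer composition; minor isomer resubmitted
Reagents that add atoms: none
Why: acid-catalysed epimerisation through the C8–C9 enol should settle on the isomer with the C8 arm trans to the octenyl CH2 and cis to the smaller, hydrogen-bonding C12 hydroxyl, and acid is used because the C8 enolate formed by base can expel the C12 hydroxyl or the C7 silyloxy group; C7 and C12 are not touched.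

Step 13
Reactants: 21 methyl (5Z,7S,8R,12R,14Z)-7-(tert-butyldimethylsilyloxy)-12-hydroxy-9-oxoprosta-5,10,14-trienoate
Product: 22 methyl (5Z,7S,8R,12S,14Z)-7-(tert-butyldimethylsilyloxy)-10,11-epoxy-12-hydroxy-9-oxoprosta-5,14-dienoate (epoxide face not defined)
Conditions: H2O2 (30 %), NaOH (cat.), MeOH, −20 to 0 °C, short reaction time
Reagents that add atoms: hydrogen peroxide, OO
Why: Weitz–Scheffer nucleophilic epoxidation, in which hydroperoxide adds in conjugate fashion only to the electron-poor enone so that both isolated Z alkenes are left alone; the epoxide configuration is irrelevant because both carbons become sp2 again, methanol makes ester exchange degenerate, and cold catalytic base limits enolate formation at C8.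

Step 14
Reactants: 22 methyl (5Z,7S,8R,12S,14Z)-7-(tert-butyldimethylsilyloxy)-10,11-epoxy-12-hydroxy-9-oxoprosta-5,14-dienoate
Product: 24 methyl (5Z,7S,8R,12S,14Z)-7-(tert-butyldimethylsilyloxy)-10-chloro-12-hydroxy-9-oxoprosta-5,10,14-trienoate, via chlorohydrin 23 (not isolated)
Conditions: HCl (2 M in Et2O), CH2Cl2, −20 °C to rt
Reagents that add atoms: hydrogen chloride, Cl
Why: acid-mediated opening of the α,β-epoxy ketone by chloride at the α carbon (C10, SN2 next to the carbonyl) gives the 2-chloro-3-hydroxy ketone, which loses water through the C9–C10 enol to the 2-chloro enone, the classical epoxy ketone to α-halo enone conversion; anhydrous HCl in a non-nucleophilic solvent is expected to spare the secondary silyl ether, and C8 and C12 are not involved.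

Step 15
Reactants: 24 methyl (5Z,7S,8R,12S,14Z)-7-(tert-butyldimethylsilyloxy)-10-chloro-12-hydroxy-9-oxoprosta-5,10,14-trienoate
Product: 25 methyl (5Z,7S,8R,12S,14Z)-10-chloro-7,12-dihydroxy-9-oxoprosta-5,10,14-trienoate
Conditions: HF·pyridine, MeCN, 0 °C to rt
Reagents that add atoms: none
Why: acidic fluoride desilylation, used instead of basic Bu4NF so that the β-oxygenated ketone is not driven into E1cB elimination.

Step 16
Reactants: 25 methyl (5Z,7S,8R,12S,14Z)-10-chloro-7,12-dihydroxy-9-oxoprosta-5,10,14-trienoate
Product: 26 punaglandin 8, methyl (5Z,7S,8R,12S,14Z)-7-acetoxy-10-chloro-12-hydroxy-9-oxoprosta-5,10,14-trienoate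
Conditions: Ac2O, pyridine, CH2Cl2, 0 °C
Reagents that add atoms: acetic anhydride, CC(=O)OC(C)=O
Why: acylation of the secondary allylic alcohol with Ac2O/pyridine without an acyl-transfer catalyst, under which the hindered tertiary C12 hydroxyl stays free; the weak base at 0 °C limits elimination of the β-acetoxy ketone, and C7 keeps its configuration because its C–O bond is not broken.

**Compound list**
1 | (Z)-oct-2-en-1-ol | CCCCC/C=C\CO | starting material
2 | (Z)-1-bromooct-2-ene | CCCCC/C=C\CBr | intermediate
3 | furan | c1ccoc1 | starting material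
4 | 2-furyllithium | [Li]c1ccco1 | intermediate (not isolated)
5 | 2-[(Z)-oct-2-enyl]furan | CCCCC/C=C\Cc1ccco1 | intermediate
6 | 2-bromo-5-[(Z)-oct-2-enyl]furan | CCCCC/C=C\Cc1ccc(Br)o1 | intermediate
7 | (R)-2,3-O-isopropylideneglyceraldehyde | O=C[C@H]1COC(C)(C)O1 | starting material
8 | (4-carboxybutyl)triphenylphosphonium bromide | OC(=O)CCCC[P+](c1ccccc1)(c1ccccc1)c1ccccc1.[Br-] | starting material
9 | sodium 5-(triphenylphosphoranylidene)pentanoate (ylide) | [Na+].[O-]C(=O)CCCC=P(c1ccccc1)(c1ccccc1)c1ccccc1 | intermediate (not isolated)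
10 | (5Z,7S)-7,8-(isopropylidenedioxy)oct-5-enoic acid | OC(=O)CCC/C=C\[C@H]1COC(C)(C)O1 | intermediate
11 | methyl (5Z,7S)-7,8-(isopropylidenedioxy)oct-5-enoate | COC(=O)CCC/C=C\[C@H]1COC(C)(C)O1 | intermediate
12 | methyl (5Z,7S)-7,8-dihydroxyoct-5-enoate | COC(=O)CCC/C=C\[C@H](O)CO | intermediate
13 | methyl (5Z,7S)-7,8-bis(tert-butyldimethylsilyloxy)oct-5-enoate | COC(=O)CCC/C=C\[C@H](O[Si](C)(C)C(C)(C)C)CO[Si](C)(C)C(C)(C)C | intermediate
14 | methyl (5Z,7S)-7-(tert-butyldimethylsilyloxy)-8-hydroxyoct-5-enoate | COC(=O)CCC/C=C\[C@H](O[Si](C)(C)C(C)(C)C)CO | intermediate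
15 | methyl (5Z,7S)-7-(tert-butyldimethylsilyloxy)-8-oxooct-5-enoate | COC(=O)CCC/C=C\[C@H](O[Si](C)(C)C(C)(C)C)C=O | intermediate
16 | 5-[(Z)-oct-2-enyl]furan-2-yllithium | CCCCC/C=C\Cc1ccc([Li])o1 | intermediate (not isolated)
17 | methyl (5Z,7S,8RS)-7-(tert-butyldimethylsilyloxy)-8-hydroxy-8-{5-[(Z)-oct-2-enyl]furan-2-yl}oct-5-enoate (both C8 epimers) | CCCCC/C=C\Cc1ccc(o1)C(O)[C@H](/C=C\CCCC(=O)OC)O[Si](C)(C)C(C)(C)C | intermediate
18 | furfuryl cation from 17 (2-alkylidene-2H-furan-1-ium form, carbinol centre erased) | CCCCC/C=C\CC1=[O+]C(C=C1)=C[C@H](/C=C\CCCC(=O)OC)O[Si](C)(C)C(C)(C)C | intermediate (not isolated)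
19 | 1,4-dihydroxypentadienyl cation C8–C12 (O-protonated enol of the Z-enedione, side chain outside on C8) | CCCCC/C=C\CC(=[OH+])/C=C\C(O)=C\[C@H](/C=C\CCCC(=O)OC)O[Si](C)(C)C(C)(C)C | intermediate (not isolated)
20 | methyl (5Z,7S,8S,12R,14Z)-7-(tert-butyldimethylsilyloxy)-12-hydroxy-9-oxoprosta-5,10,14-trienoate (C8 arm trans to the C12 hydroxyl) | CCCCC/C=C\C[C@@]1(O)C=CC(=O)[C@H]1[C@H](/C=C\CCCC(=O)OC)O[Si](C)(C)C(C)(C)C | intermediate
21 | methyl (5Z,7S,8R,12R,14Z)-7-(tert-butyldimethylsilyloxy)-12-hydroxy-9-oxoprosta-5,10,14-trienoate (C8 arm cis to the C12 hydroxyl, trans to the octenyl chain) | CCCCC/C=C\C[C@@]1(O)C=CC(=O)[C@@H]1[C@H](/C=C\CCCC(=O)OC)O[Si](C)(C)C(C)(C)C | intermediate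
22 | methyl (5Z,7S,8R,12S,14Z)-7-(tert-butyldimethylsilyloxy)-10,11-epoxy-12-hydroxy-9-oxoprosta-5,14-dienoate (epoxide face not defined) | CCCCC/C=C\C[C@@]1(O)C2OC2C(=O)[C@@H]1[C@H](/C=C\CCCC(=O)OC)O[Si](C)(C)C(C)(C)C | intermediate
23 | methyl (5Z,7S,8R,12S,14Z)-7-(tert-butyldimethylsilyloxy)-10-chloro-11,12-dihydroxy-9-oxoprosta-5,14-dienoate (C10, C11 not defined) | CCCCC/C=C\C[C@@]1(O)C(O)C(Cl)C(=O)[C@@H]1[C@H](/C=C\CCCC(=O)OC)O[Si](C)(C)C(C)(C)C | intermediate (not isolated)
24 | methyl (5Z,7S,8R,12S,14Z)-7-(tert-butyldimethylsilyloxy)-10-chloro-12-hydroxy-9-oxoprosta-5,10,14-trienoate | CCCCC/C=C\C[C@@]1(O)C=C(Cl)C(=O)[C@@H]1[C@H](/C=C\CCCC(=O)OC)O[Si](C)(C)C(C)(C)C | intermediate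
25 | methyl (5Z,7S,8R,12S,14Z)-10-chloro-7,12-dihydroxy-9-oxoprosta-5,10,14-trienoate | CCCCC/C=C\C[C@@]1(O)C=C(Cl)C(=O)[C@@H]1[C@H](/C=C\CCCC(=O)OC)O | intermediate
26 | punaglandin 8, methyl (5Z,7S,8R,12S,14Z)-7-acetoxy-10-chloro-12-hydroxy-9-oxoprosta-5,10,14-trienoate | CCCCC/C=C\C[C@@]1(O)C=C(Cl)C(=O)[C@@H]1[C@H](/C=C\CCCC(=O)OC)OC(C)=O | target

**Totals**
Total step count: 16.
Longest linear sequence: 13 steps (steps 4 to 16, from 7).

**Steps most likely to fail**

Step 11. The process at risk is the transfer of configuration from C7 to C12. Weak facial selectivity in the conrotation would give both ring diastereomers; these can be separated because C7 tags them, but at the cost of material. A facial preference opposite to the one assumed, or the octenyl chain taking the outside position on C12, would give the C12 epimer, and no later step can repair that. Loss of the C7 silyloxy group once the C9 ketone exists is the second hazard. Fallback (sets out from alcohol 1 and diol 12, comes back at 21): the ring is made first, with its absolute configuration taken from bought (R)-4-(tert-butyldimethylsilyloxy)cyclopent-2-en-1-one, and the C7–C8 bond is then made by an aldol reaction. Alcohol 1 is converted (MsCl, LiCl, 2,4,6-collidine, DMF, 0 °C) into (Z)-1-chlorooct-2-ene F1. Reactive barium (from BaI2 and lithium biphenylide, THF, −78 °C) turns it into (Z)-oct-2-enylbarium chloride F2, an allylic barium reagent of the kind that adds to ketones at its α carbon with the Z geometry kept. Its 1,2-addition to the silyloxy enone, anti to the silyloxy group, gives (1S,4R)-4-(tert-butyldimethylsilyloxy)-1-[(Z)-oct-2-enyl]cyclopent-2-en-1-ol F3. Bu4NF then gives the cis diol (1S,4R)-1-[(Z)-oct-2-enyl]cyclopent-2-ene-1,4-diol F4, and MnO2 oxidises only its secondary allylic alcohol to (S)-4-hydroxy-4-[(Z)-oct-2-enyl]cyclopent-2-en-1-one F5. Glycol cleavage of 12 (NaIO4, THF/H2O, 0 °C) gives methyl (Z)-7-oxohept-5-enoate F6, used cold and at once. The dianion of F5 (LiN(i-Pr)2, 2.2 equiv, THF, −78 °C) adds to F6; C8 should settle trans to the octenyl chain, and the (7S) aldol product methyl (5Z,7S,8R,12R,14Z)-7,12-dihydroxy-9-oxoprosta-5,10,14-trienoate F7 is separated from its C7 epimer. Silylation of its secondary hydroxyl (TBSCl, imidazole, DMF) gives 21. This material would also serve to prove the configuration of 21 made by the main route.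

Step 10. The process at risk is proton abstraction at C7 of aldehyde 15 by the basic furyllithium, which would cost the C7 configuration and move the double bond into conjugation; attack at the methyl ester is the lesser risk. Fallback (sets out from 14, comes back at 17): acylation followed by reduction instead of carbonyl addition. Alcohol 14 is oxidised (TEMPO cat., PhI(OAc)2, MeCN/H2O) to (2S,3Z)-2-(tert-butyldimethylsilyloxy)-8-methoxy-8-oxooct-3-enoic acid F8. Coupling with MeNHOMe·HCl (carbodiimide, i-Pr2NEt) gives the N-methoxy-N-methyl amide methyl (5Z,7S)-7-(tert-butyldimethylsilyloxy)-8-[methoxy(methyl)amino]-8-oxooct-5-enoate F9, whose α-hydrogen is far less acidic than that of the aldehyde. Furyllithium 16 adds once to F9 and, after hydrolysis of the chelate, gives the 2-acylfuran methyl (5Z,7S)-7-(tert-butyldimethylsilyloxy)-8-{5-[(Z)-oct-2-enyl]furan-2-yl}-8-oxooct-5-enoate F10. NaBH4 with CeCl3·7H2O in MeOH at −40 °C reduces the ketone to 17, whose carbinol configuration does not matter.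

Step 14. The process at risk is the fate of the protonated epoxy ketone: a pinacol-type shift of a C12 substituent to C11 (the substrate is a 2,3-epoxy alcohol), loss of the silyl group, or a stop at the chlorohydrin without dehydration. The base sensitivity of 21 and 22 in step 13 belongs to the same problem. Fallback (sets out from 22, comes back at 24): the C–Cl bond formation and the dehydration are separated and strong acid is left out. Chloride is delivered by SN2 at C10 from LiCl with AcOH as a mild proton source in THF, and chlorohydrin 23 is isolated. Its secondary C11 hydroxyl is then converted (MsCl, Et3N, CH2Cl2, −30 °C) into the mesylate methyl (5Z,7S,8R,12S,14Z)-7-(tert-butyldimethylsilyloxy)-10-chloro-12-hydroxy-11-(methylsulfonyloxy)-9-oxoprosta-5,14-dienoate F11, which loses methanesulfonate by E1cB through the more acidic C10 position in the same flask to give 24.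

**Further compounds**
F1 | step 11 | (Z)-1-chlorooct-2-ene | CCCCC/C=C\CCl
F2 | step 11 | (Z)-oct-2-enylbarium chloride | CCCCC/C=C\C[Ba]Cl
F3 | step 11 | (1S,4R)-4-(tert-butyldimethylsilyloxy)-1-[(Z)-oct-2-enyl]cyclopent-2-en-1-ol | CCCCC/C=C\C[C@@]1(O)C=C[C@H](O[Si](C)(C)C(C)(C)C)C1
F4 | step 11 | (1S,4R)-1-[(Z)-oct-2-enyl]cyclopent-2-ene-1,4-diol | CCCCC/C=C\C[C@@]1(O)C=C[C@H](O)C1
F5 | step 11 | (S)-4-hydroxy-4-[(Z)-oct-2-enyl]cyclopent-2-en-1-one | CCCCC/C=C\C[C@@]1(O)C=CC(=O)C1
F6 | step 11 | methyl (Z)-7-oxohept-5-enoate | COC(=O)CCC/C=C\C=O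
F7 | step 11 | methyl (5Z,7S,8R,12R,14Z)-7,12-dihydroxy-9-oxoprosta-5,10,14-trienoate | CCCCC/C=C\C[C@@]1(O)C=CC(=O)[C@@H]1[C@H](/C=C\CCCC(=O)OC)O
F8 | step 10 | (2S,3Z)-2-(tert-butyldimethylsilyloxy)-8-methoxy-8-oxooct-3-enoic acid | COC(=O)CCC/C=C\[C@H](O[Si](C)(C)C(C)(C)C)C(=O)O
F9 | step 10 | methyl (5Z,7S)-7-(tert-butyldimethylsilyloxy)-8-[methoxy(methyl)amino]-8-oxooct-5-enoate | COC(=O)CCC/C=C\[C@H](O[Si](C)(C)C(C)(C)C)C(=O)N(C)OC
F10 | step 10 | methyl (5Z,7S)-7-(tert-butyldimethylsilyloxy)-8-{5-[(Z)-oct-2-enyl]furan-2-yl}-8-oxooct-5-enoate | CCCCC/C=C\Cc1ccc(o1)C(=O)[C@H](/C=C\CCCC(=O)OC)O[Si](C)(C)C(C)(C)C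
F11 | step 14 | methyl (5Z,7S,8R,12S,14Z)-7-(tert-butyldimethylsilyloxy)-10-chloro-12-hydroxy-11-(methylsulfonyloxy)-9-oxoprosta-5,14-dienoate | CCCCC/C=C\C[C@@]1(O)C(OS(C)(=O)=O)C(Cl)C(=O)[C@@H]1[C@H](/C=C\CCCC(=O)OC)O[Si](C)(C)C(C)(C)C
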